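**Retrosynthetic overview**

1. The strategy rests on rings A and B. The ent-trans-decalin of the target (oxygen on C3, quaternary C4 with equatorial C18 methyl and axial C19–O, trans C5–H/C10–CH3, side chain on C9) is that of andrographolide, whose butenolide (C13–C16) is joined to the decalin only through C12=C13.
2. Axial 3-OH ⇐ 3-ketone ⇐ equatorial 3-OH (oxidation, then equatorial hydride delivery); 19-acetate ⇐ 3,19-diol 15-acid ⇐ methyl ester acetonide.
3. C12–C13 ⇐ copper/bisphosphine-catalysed asymmetric conjugate addition of the C12 Grignard reagent to methyl (E)-crotonate, which sets C13.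
4. C12 bromide ⇐ C12 alcohol with C7=C8 ⇐ (alkene isomerisation, aldehyde reduction) ⇐ C12 aldehyde ⇐ permanganate cleavage of C12=C13 in andrographolide 3,19-acetonide.
5. Ring order: no carbocycle is built; rings A and B are bought intact, and only the temporary dioxane of the acetonide is closed (step 1) and opened (step 8).

Key step: step 2

The Tol-BINAP enantiomer is chosen to send the alkyl group to the Si face of C13 of the (E)-crotonate (13R); the sense of induction is to be established on a simple primary alkylmagnesium bromide, and that trial decides which enantiomer is used.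

**Route**

Step 1
Reactants: 1 andrographolide
Product: 2 3,19-O-isopropylideneandrographolide (dioxane across O3 and O19; 14-OH free)
Conditions: 2,2-dimethoxypropane, PPTS (cat.), CH2Cl2, rt → 40 °C
Reagents that add atoms: 2,2-dimethoxypropane, COC(C)(C)OC
Why: Acid-catalysed transketalisation (acetonide formation): the equatorial 3-OH and the axial C19 hydroxymethyl on C4 are gauche and close a six-membered 1,3-dioxane, the lone 14-OH has no diol partner, and no stereocentre is touched.

Step 2
Reactants: 2 3,19-O-isopropylideneandrographolide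
Product: 3 3,19-O-isopropylidene-13,14,15,16-tetranor-ent-labd-8(17)-en-12-al (C12 aldehyde of the decalin core)
Conditions: KMnO4 (1.4 equiv, in portions), THF/H2O (20:1), −10 → 0 °C; filtration through Celite
Reagents that add atoms: potassium permanganate, [K+].[O-][Mn](=O)(=O)=O
Why: Permanganate adds across C12=C13 in a [3+2] manner to a cyclic manganate diester, which fragments with scission of the C12–C13 bond to the C12 aldehyde and a water-soluble 3-oxo-lactone, the manganese ending as MnO2. The closest known reaction type is the permanganate (Lemieux–von Rudloff-type) oxidative cleavage used for side-chain degradation of labdanes. No ring is closed and no stereocentre is created; C4, C5, C9 and C10 lie outside the reacting bond, and C9 is β to the new carbonyl and cannot epimerise. The selectivity needed is C12=C13 over the 1,1-disubstituted C8=C17 alkene: permanganate reacts faster with the conjugated, lactone-polarised alkylidene bond, C8=C17 is shielded by the C10 methyl group and the C9 substituent, and low temperature with a limited amount of oxidant added in portions keeps the reaction there. The 3,19-diol is masked as the acetonide so that no alcohol of the product can be oxidised, and a bicarbonate wash removes any over-oxidised acidic material.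

Step 3
Reactants: 3 C12 aldehyde
Product: 4 3,19-O-isopropylidene-13,14,15,16-tetranor-ent-labd-8(17)-en-12-ol
Conditions: NaBH4, MeOH, 0 °C; aqueous work-up
Reagents that add atoms: none
Why: Borohydride reduction of an aldehyde; NaBH4 leaves the acetonide and the alkene untouched, and prompt reduction removes the aldehyde before it can undergo a carbonyl-ene reaction with C8=C17.

Step 4
Reactants: 4 C12 alcohol with C8=C17
Product: 5 3,19-O-isopropylidene-13,14,15,16-tetranor-ent-labd-7-en-12-ol (C7=C8 in ring B, C17 now a methyl group)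
Conditions: chloro[N,N'-bis(3,5-di-tert-butylsalicylidene)cyclohexane-1,2-diaminato]cobalt (trivalent cobalt, 5 mol%), PhSiH3 (10 mol%), benzene, rt
Reagents that add atoms: none
Why: Cobalt-hydride hydrogen-atom-transfer alkene isomerisation: the cobalt hydride gives a hydrogen atom to C17, the tertiary C8 radical returns a hydrogen atom from the C7 methylene (the C9–H is tertiary and flanked by quaternary C10 and the C11 chain), the trisubstituted product reacts much more slowly, and C9 is not part of the radical and keeps its configuration.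

Step 5
Reactants: 5 C12 alcohol with C7=C8
Product: 6 12-bromo-3,19-O-isopropylidene-13,14,15,16-tetranor-ent-labd-7-ene
Conditions: CBr4, PPh3, 2,6-lutidine (0.2 equiv), CH2Cl2, 0 °C
Reagents that add atoms: carbon tetrabromide, BrC(Br)(Br)Br
Why: Appel bromination of a primary alcohol through the alkoxyphosphonium salt and SN2 displacement by bromide; the medium is essentially neutral, so the acetonide and the trisubstituted alkene survive.

Step 6
Reactants: 6 C12 bromide; 7 methyl (E)-but-2-enoate (methyl crotonate)
Product: 9 methyl (13R)-3,19-(isopropylidenedioxy)-ent-labd-7-en-15-oate, via C12 alkylmagnesium bromide 8 (not isolated)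
Conditions: Mg turnings (I2 crystal), Et2O, reflux; then slow addition to 7 (1.5 equiv), CuI (2 mol%), Tol-BINAP (3 mol%, using the enantiomer that gives 9), t-BuOMe, −40 °C; aq. NH4Cl
Reagents that add atoms: magnesium, [Mg] (kept only in 8; no reagent atom remains in 9)
Why: Grignard formation followed by copper/bisphosphine-catalysed asymmetric conjugate addition to an enoate: the ligated organocopper species forms a π-complex with the crotonate and transfers the C12 alkyl group to one face of C13 through a trivalent copper intermediate, so that C13 (R) is set by the ligand alone, the decalin stereocentres being too remote to interfere; the acetonide is inert to the organomagnesium reagent.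

Step 7
Reactants: 9 methyl ester acetonide
Product: 10 (13R)-3,19-(isopropylidenedioxy)-ent-labd-7-en-15-oic acid
Conditions: LiOH·H2O (3 equiv), THF/MeOH/H2O, rt; then 0.5 M HCl to pH 4, 0 °C
Reagents that add atoms: lithium hydroxide, [Li+].[OH-]
Why: Saponification by acyl–oxygen cleavage; C13 is β to the carboxyl group and cannot epimerise, and the acetonide is stable to base and to the brief, cold acidification.

Step 8
Reactants: 10 acid acetonide
Product: 11 (13R)-3,19-dihydroxy-ent-labd-7-en-15-oic acid (equatorial 3-OH, 3R)
Conditions: AcOH/THF/H2O (3:1:1), 40 °C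
Reagents that add atoms: none
Why: Acid-catalysed acetal hydrolysis; aqueous acetic acid is too weak to protonate the trisubstituted C7=C8 alkene, and both C–O bonds of the diol stay intact.

Step 9
Reactants: 11 3,19-diol 15-acid
Product: 12 (13R)-19-acetoxy-3-hydroxy-ent-labd-7-en-15-oic acid (equatorial 3-OH, the 3-epimer of the target)
Conditions: Ac2O (1.5 equiv), pyridine, CH2Cl2, −20 → 0 °C; then H2O/THF, rt
Reagents that add atoms: acetic anhydride, CC(=O)OC(C)=O
Why: Selective acylation: the primary C19-OH reacts with Ac2O/pyridine at low temperature faster than the secondary 3-OH next to quaternary C4, and the C15 mixed anhydride formed alongside is hydrolysed in the aqueous quench.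

Step 10
Reactants: 12 19-acetate with equatorial 3-OH
Product: 13 (13R)-19-acetoxy-3-oxo-ent-labd-7-en-15-oic acid
Conditions: Dess–Martin periodinane (1.3 equiv), CH2Cl2, 0 °C → rt
Reagents that add atoms: none
Why: Dess–Martin oxidation of a secondary alcohol; the ketone cannot expel the β-acetoxy group because C4 is quaternary, and the free acid and the alkene are inert to the periodinane.

Step 11
Reactants: 13 3-ketone 19-acetate
Product: 14 (3S,4R,5S,9R,10S,13R)-19-acetoxy-3-hydroxy-ent-labd-7-en-15-oic acid (axial 3-OH; target CNP0218903.1)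
Conditions: LiBH(s-Bu)3 (2.3 equiv), THF, −78 °C; AcOH quench at −78 °C, then H2O
Reagents that add atoms: none
Why: Stereoselective ketone reduction by a bulky trialkylborohydride: LiBH(s-Bu)3 avoids the axial trajectory past the axial hydrogens on C1 and C5 and delivers hydride equatorially, giving the axial 3-alcohol trans-diaxial to the C19 acetoxymethyl group; the first equivalent only deprotonates the acid, the carboxylate and the neopentyl acetate are not reduced at −78 °C, and the axial hydroxyl, being anti to C19, cannot take over the acetyl group.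

**Compound list**

1 | andrographolide | OC[C@@]1(C)[C@H]2CCC(=C)[C@@H](C/C=C3/C(=O)OC[C@H]3O)[C@]2(C)CC[C@H]1O | starting material
2 | 3,19-O-isopropylideneandrographolide | CC1(C)OC[C@@]2(C)[C@H]3CCC(=C)[C@@H](C/C=C4/C(=O)OC[C@H]4O)[C@]3(C)CC[C@H]2O1 | intermediate
3 | 3,19-O-isopropylidene-13,14,15,16-tetranor-ent-labd-8(17)-en-12-al | CC1(C)OC[C@@]2(C)[C@H]3CCC(=C)[C@@H](CC=O)[C@]3(C)CC[C@H]2O1 | intermediate
4 | 3,19-O-isopropylidene-13,14,15,16-tetranor-ent-labd-8(17)-en-12-ol | CC1(C)OC[C@@]2(C)[C@H]3CCC(=C)[C@@H](CCO)[C@]3(C)CC[C@H]2O1 | intermediate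
5 | 3,19-O-isopropylidene-13,14,15,16-tetranor-ent-labd-7-en-12-ol | CC1(C)OC[C@@]2(C)[C@H]3CC=C(C)[C@@H](CCO)[C@]3(C)CC[C@H]2O1 | intermediate
6 | 12-bromo-3,19-O-isopropylidene-13,14,15,16-tetranor-ent-labd-7-ene | CC1(C)OC[C@@]2(C)[C@H]3CC=C(C)[C@@H](CCBr)[C@]3(C)CC[C@H]2O1 | intermediate
7 | methyl (E)-but-2-enoate | C/C=C/C(=O)OC | starting material
8 | C12 alkylmagnesium bromide of 6 (not isolated) | CC1(C)OC[C@@]2(C)[C@H]3CC=C(C)[C@@H](CC[Mg]Br)[C@]3(C)CC[C@H]2O1 | intermediate
9 | methyl (13R)-3,19-(isopropylidenedioxy)-ent-labd-7-en-15-oate | CC1(C)OC[C@@]2(C)[C@H]3CC=C(C)[C@@H](CC[C@@H](C)CC(=O)OC)[C@]3(C)CC[C@H]2O1 | intermediate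
10 | (13R)-3,19-(isopropylidenedioxy)-ent-labd-7-en-15-oic acid | CC1(C)OC[C@@]2(C)[C@H]3CC=C(C)[C@@H](CC[C@@H](C)CC(=O)O)[C@]3(C)CC[C@H]2O1 | intermediate
11 | (13R)-3,19-dihydroxy-ent-labd-7-en-15-oic acid (equatorial 3-OH) | OC[C@@]1(C)[C@H]2CC=C(C)[C@@H](CC[C@@H](C)CC(=O)O)[C@]2(C)CC[C@H]1O | intermediate
12 | (13R)-19-acetoxy-3-hydroxy-ent-labd-7-en-15-oic acid (equatorial 3-OH) | CC(=O)OC[C@@]1(C)[C@H]2CC=C(C)[C@@H](CC[C@@H](C)CC(=O)O)[C@]2(C)CC[C@H]1O | intermediate
13 | (13R)-19-acetoxy-3-oxo-ent-labd-7-en-15-oic acid | CC(=O)OC[C@@]1(C)[C@H]2CC=C(C)[C@@H](CC[C@@H](C)CC(=O)O)[C@]2(C)CCC1=O | intermediate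
14 | (3S,4R,5S,9R,10S,13R)-19-acetoxy-3-hydroxy-ent-labd-7-en-15-oic acid (axial 3-OH), CNP0218903.1 | CC(=O)OC[C@@]1(C)[C@H]2CC=C(C)[C@@H](CC[C@@H](C)CC(=O)O)[C@]2(C)CC[C@@H]1O | target

**Step count**

Total step count: 11. Longest linear sequence: 11 steps (1 → 14).

**Steps most likely to fail**

Step 6. The chiral copper catalyst may discriminate the two faces of the crotonate poorly with this large Grignard reagent, and uncatalysed 1,2-addition or enolate–crotonate oligomerisation may compete. The resulting C13 epimers would differ only far from the decalin and would be hard to separate. The fallback replaces catalyst control by auxiliary control; it sets out from 8 (made from 6 as in step 6) and comes back at 10. (R)-4-Phenyloxazolidin-2-one is N-acylated (n-BuLi, (E)-crotonyl chloride, THF, −78 °C) to (R)-3-[(E)-but-2-enoyl]-4-phenyloxazolidin-2-one F1. Reagent 8 is added to it with CuBr·SMe2 (1 equiv) in THF/Me2S at −40 °C to give the 3-[(13R)-3,19-(isopropylidenedioxy)-ent-labd-7-en-15-oyl]-(R)-4-phenyloxazolidin-2-one F2. The magnesium-chelated syn-s-cis imide should be attacked anti to the phenyl group, on the Si face of C13, and any minor C13 epimer is now a diastereomer close to the auxiliary and separable by chromatography or crystallisation. LiOH/H2O2 in THF/H2O at 0 °C then cleaves the imide to acid 10 and returns the auxiliary.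

Step 4. Hydrogen return from C9–H instead of C7–H would give the tetrasubstituted C8=C9 isomer, and incomplete conversion would leave alkene isomers that are hard to separate. The fallback builds the C7=C8 alkene regiospecifically; it sets out from 4 and comes back at 5. Silylation (TBSCl, imidazole, DMF) should give the 12-O-tert-butyldimethylsilyl ether of 4 F3. Ozonolysis (O3, CH2Cl2/MeOH, −78 °C; Me2S) should give the 17-nor-8-ketone F4, in which the equatorial C9 substituent is the stable epimer. Kinetic deprotonation at the C7 methylene and triflation (KN(SiMe3)2, PhNTf2, THF, −78 °C) should give the C7-enol triflate F5; the tertiary, shielded C9–H is not removed. Iron-catalysed cross-coupling (Fe(acac)3 cat., MeMgBr, THF/NMP, −30 °C) installs the C17 methyl group to give the silyl ether of 5 F6, and TBAF in THF releases 5.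

Step 11. Hydride may be delivered in part along the axial trajectory, returning the equatorial alcohol 12. Hydride may also attack the C19 acetate, after which the freed 3-keto-19-alkoxide loses formaldehyde by retro-aldol cleavage. The fallback uses intramolecular hydride delivery from O19 instead of steric approach control; it sets out from 11 and comes back at 14. Tritylation of the primary alcohol (TrCl, pyridine, DMAP, 50 °C) should give the 19-O-trityl ether F7. Dess–Martin oxidation gives the 19-O-trityl 3-ketone F8, and 80% aqueous AcOH at rt removes the trityl group under acidic conditions that do not trigger retro-aldol cleavage, giving the 19-hydroxy-3-ketone F9. Evans–Saksena reduction (Me4NBH(OAc)3, MeCN/AcOH, −20 °C) binds boron to O19 and delivers hydride to the face of C3 on which the axial C19 sits, that is equatorially, to give the 3-epi-3,19-diol acid with axial 3-OH F10. Acetylation (Ac2O, pyridine, CH2Cl2, 0 °C) then takes place at the primary C19-OH, the axial 3-OH being more hindered and anti to C19, and gives 14.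

**Further compounds**

F1 | step 6 | (R)-3-[(E)-but-2-enoyl]-4-phenyloxazolidin-2-one | C/C=C/C(=O)N1C(=O)OC[C@H]1c2ccccc2
F2 | step 6 | 3-[(13R)-3,19-(isopropylidenedioxy)-ent-labd-7-en-15-oyl]-(R)-4-phenyloxazolidin-2-one | CC1(C)OC[C@@]2(C)[C@H]3CC=C(C)[C@@H](CC[C@@H](C)CC(=O)N4C(=O)OC[C@H]4c5ccccc5)[C@]3(C)CC[C@H]2O1
F3 | step 4 | 12-O-tert-butyldimethylsilyl ether of 4 | CC1(C)OC[C@@]2(C)[C@H]3CCC(=C)[C@@H](CCO[Si](C)(C)C(C)(C)C)[C@]3(C)CC[C@H]2O1
F4 | step 4 | 17-nor-8-ketone silyl ether | CC1(C)OC[C@@]2(C)[C@H]3CCC(=O)[C@@H](CCO[Si](C)(C)C(C)(C)C)[C@]3(C)CC[C@H]2O1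
F5 | step 4 | C7-enol triflate silyl ether | CC1(C)OC[C@@]2(C)[C@H]3CC=C(OS(=O)(=O)C(F)(F)F)[C@@H](CCO[Si](C)(C)C(C)(C)C)[C@]3(C)CC[C@H]2O1
F6 | step 4 | 12-O-tert-butyldimethylsilyl ether of 5 | CC1(C)OC[C@@]2(C)[C@H]3CC=C(C)[C@@H](CCO[Si](C)(C)C(C)(C)C)[C@]3(C)CC[C@H]2O1
F7 | step 11 | 19-O-trityl ether of 11 | C(c1ccccc1)(c1ccccc1)(c1ccccc1)OC[C@@]1(C)[C@H]2CC=C(C)[C@@H](CC[C@@H](C)CC(=O)O)[C@]2(C)CC[C@H]1O
F8 | step 11 | 19-O-trityl 3-ketone acid | C(c1ccccc1)(c1ccccc1)(c1ccccc1)OC[C@@]1(C)[C@H]2CC=C(C)[C@@H](CC[C@@H](C)CC(=O)O)[C@]2(C)CCC1=O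
F9 | step 11 | (13R)-19-hydroxy-3-oxo-ent-labd-7-en-15-oic acid | OC[C@@]1(C)[C@H]2CC=C(C)[C@@H](CC[C@@H](C)CC(=O)O)[C@]2(C)CCC1=O
F10 | step 11 | (13R)-3,19-dihydroxy-ent-labd-7-en-15-oic acid with axial 3-OH (3-epimer of 11) | OC[C@@]1(C)[C@H]2CC=C(C)[C@@H](CC[C@@H](C)CC(=O)O)[C@]2(C)CC[C@@H]1O
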